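# Synthesis proposal for CNP0308311.1 (22): one-flask double O-cyclisation of an alkynyl bis-phenol

## The problem

CNP0308311.1 (22) is made of two benzo-fused oxygen heterocycles joined by one bond between C5 of a 2,3-dihydrobenzofuran and C2' of a benzofuran. The dihydrobenzofuran carries a 4-hydroxy-3-methoxyphenyl group at C2, a hydroxymethyl group at C3 and a methoxy group at C7. The benzofuran carries a methoxy group at C7' and a 3-hydroxypropyl chain at C5'.

The only stereocentres are the adjacent C2 (S) and C3 (R), trans on the five-membered ring. They are not equivalent. C2 is a benzylic aryl ether para to a free phenol, so it can open to a p-quinone methide and close again; it can therefore be set under thermodynamic control by C3. C3 has no such escape and must be introduced in the absolute sense. C3 controls C2, never the reverse.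

The fragile parts are the three electron-rich guaiacyl-type rings (one a free, oxidisable phenol), the C2–O1 benzylic ether (cleaved by hydrogenolysis, re-ionised by strong acid) and the benzofuran. Benzyl ethers and late hydrogenations are therefore poor choices, and as little as possible should be done once both rings exist.

The feature that allows a short endgame is that each heterocycle ends in an aryl–O–C bond to a phenol oxygen already sitting on its carbocycle:

- O1–C2 can come from addition of the C7a phenol to the quinone methide of a 4-hydroxybenzylic alcohol.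
- O1'–C2' (ring O1', C2', C3', C3a', C7a') is the enol ether of a 2-alkynylphenol, with the alkyne standing for C2'–C3'.

An acyclic diarylalkyne with two phenols and one benzylic alcohol thus differs from the target only by one molecule of water.

## Retrosynthesis

**22 ⇒ 19 (O1–C2 and O1'–C2').** Both ring C–O bonds are cut at once, giving hexol 19, a diarylalkyne with a free phenol ortho to the alkyne, a free phenol ortho to the three-carbon side chain and a 4-hydroxybenzylic alcohol. Cutting C–O rather than a ring C–C bond keeps the whole carbon skeleton intact. 19 has a single stereocentre that matters (C2 of the propanediol, the future C3), because the carbinol carbon becomes planar in quinone methide 21. The forward reaction needs one flask in which AuCl3 (trivalent gold) adds the ortho phenol across the alkyne to give benzofuran diol 20, and acid ionises the benzylic alcohol so that the second phenol closes the trans ring.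

**19 ⇒ 18 (O–Si bonds).** The six hydroxyl groups of 19 cannot all be carried through the fragment chemistry. Four are masked as silyl ethers in 18 (three phenols and the propanol). Benzyl ethers are excluded by the alkyne and acetal groups by the acid-sensitive benzylic alcohol, whereas buffered fluoride touches neither. The forward step must liberate the 2-alkynylphenol without letting its phenoxide cyclise.

**18 ⇒ 13 + 17 (aryl C5–C(sp) bond).** Cutting the bond between the central ring and the alkyne divides the molecule into the chiral aryl bromide 13 and the terminal alkyne 17. This is the convergent cut. The bromine is already present in starting material 1 and is inert through the aldol sequence, and the ethynyl group is built on the simple achiral fragment. The forward Sonogashira coupling must engage an electron-rich aryl bromide at low temperature, and the phenol ortho to the alkyne must stay silylated so that the benzofuran does not form early.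

**17 ⇒ 16 ⇒ 15 ⇒ 14 (ethynyl C–C bond, O–Si, C–I).** The ethynyl group is traced to aryl iodide 16, its two silyl ethers to iodophenol 15, and the iodine to dihydroconiferyl alcohol 14. In 14 the only position activated by the phenol is the free ortho carbon. Each forward step is a standard operation on a small molecule.

**13 ⇒ 12 ⇒ 8 + 10 (C1–C2 bond of the propanediol, future C2–C3).** The primary alcohol of 13 is the reduced acyl group of imide 12. 12 is the syn aldol adduct of arylacetyl imide 8 and silylated vanillin 10. This single C–C bond formation assembles the full three-carbon unit with both aryl groups and sets the aryl-bearing centre from the auxiliary. The accompanying carbinol centre is of no consequence. The forward reaction needs a Z boron enolate of a hindered arylacetyl imide and tolerance of two aryl silyl ethers and the aryl bromide.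

**8 ⇒ 5 + 6; 5 ⇒ 4 ⇒ 3 ⇒ 2 ⇒ 1 (N-acyl bond; one-carbon homologation).** Imide 8 comes from arylacetic acid 5 and oxazolidinone 6 through mixed anhydride 7. Acid 5 is the one-carbon homologue of aldehyde 1, reached through TIPS ether 2, enol ether 3 and aldehyde 4. The TIPS group is chosen because it survives the enol ether hydrolysis and does not migrate to the diol later.

**10 ⇒ 9 (O–Si).** Vanillin 9 is silylated so that its phenol does not quench the boron enolate.

## Roads not taken

**Alternative 1: ring contraction of a flavanone.** The cut is C3–C3a of the dihydrobenzofuran. Going forward, (2S)-flavanone A1 would be treated with PhI(OAc)2 (trivalent iodine) and H2SO4 in HC(OMe)3. The fused aryl carbon migrates from C4 to C3 and the pyranone contracts to the trans methyl ester A2.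

- Merits: the trans relationship comes from a stereospecific 1,2-shift, not from equilibration. C3 is never next to a cation. The bromine in A2 allows a late, modular benzofuran attachment.
- Weak points for this target: the single stereocentre of A1 is lost easily by reversible retro-oxa-Michael ring opening, and the key step runs in strong acid. The electron-rich 2-aryl group invites competing migration of that group or dehydrogenation of the pyranone. After A2 there remain ester reduction, benzofuran construction and removal of a benzyl ether by hydrogenolysis next to the C2–O1 benzylic ether.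
- Comparison: Alternative 1 controls the trans geometry more rigorously. The chosen plan sets against it an auxiliary-controlled centre that is configurationally secure once reduced, and an endgame in which both rings form last with nothing left to do.

**Alternative 2: Stobbe benzannulation of the benzofuran benzo ring.** The cut is C7'–C7a' (and, one step earlier, the C4'–C5' double bond). Furan-3-carbaldehyde A3, already carrying the complete dihydrobenzofuran, would be condensed with dimethyl succinate to half-ester A4. Ac2O and NaOAc would then acylate the furan alpha carbon and give the 7-acetoxybenzofuran-5-carboxylate A5.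

- Merits: each reaction is classical and scalable, needs no precious metal, and the oxygenation pattern of the new benzene ring is unambiguous.
- Weak points: the key step does nothing for the stereochemical problem. Both stereocentres must be made beforehand and carried through KOt-Bu and hot Ac2O. After A5 the acetate must be exchanged for a methyl ether, the ester extended by two carbons to the hydroxypropyl chain, and two benzyl ethers removed with H2 over Pd/C beside a benzylic ether.
- Comparison: this is the most conservative road, and in reliability of its individual steps it is at least the equal of the chosen plan. It is roughly twice as long and fully linear, whereas the chosen plan is convergent and its key step delivers the final skeleton.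

**Alternative 3: auxiliary-directed oxidative cross-coupling.** The cuts are C3–C3a and O1–C2. Ag2O would oxidise ferulate imide A6, whose auxiliary is of the hand appropriate for the target configuration, and benzofuran phenol A7. The ferulate beta-carbon radical would couple with the free ortho carbon of A7, and the phenol would add to the resulting quinone methide to give A8, which a reduction converts to the target.

- Merits: it is by far the shortest route, it is biomimetic, it needs no phenol protection, and it forms a C–C and a C–O bond in one step.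
- Weak points: two different phenoxyl radicals must cross-couple. A6 homodimerises readily in several modes. A7 can homocouple or react at the electron-rich benzofuran C3'. The facial bias of a remote auxiliary on a radical coupling is modest. Low conversion to a complex mixture is the expected outcome.
- Comparison: in step count Alternative 3 is clearly better. The chosen plan gives up that brevity for bond formations in which each atom has only one possible partner and for a stereocentre set in a closed transition state.

Key step: step 14

## Route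

Assumption on the chemistry: 1, 6, 9, 14 and all reagents are taken as commercial. The syn aldol should give the 1S carbinol drawn for 12, 13, 18, 19 and 20, but because this carbon becomes planar in step 14 either C1 epimer, or a mixture, is an equally valid precursor.

Step 1
Reactants: 1 5-bromo-2-hydroxy-3-methoxybenzaldehyde
Product: 2 5-bromo-3-methoxy-2-(triisopropylsilyloxy)benzaldehyde
Conditions: TIPSOTf, 2,6-lutidine, CH2Cl2, 0 °C → rt
Reagents that add atoms: triisopropylsilyl trifluoromethanesulfonate, CC(C)[Si](C(C)C)(C(C)C)OS(=O)(=O)C(F)(F)F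
Why: Silyl ether formation on a phenol; the silyl triflate overcomes the hydrogen bond to the aldehyde and the two ortho substituents. The TIPS ether is chosen because it withstands the aqueous acid of step 3 and does not migrate to the diol oxygens after step 8.

Step 2
Reactants: 2 5-bromo-3-methoxy-2-(triisopropylsilyloxy)benzaldehyde
Product: 3 [4-bromo-2-methoxy-6-(2-methoxyethenyl)phenoxy]triisopropylsilane as an E/Z mixture
Conditions: Ph3P(CH2OMe)Cl, KN(SiMe3)2, THF, 0 °C; then 2, 0 °C → rt
Reagents that add atoms: (methoxymethyl)triphenylphosphonium chloride, COC[P+](c1ccccc1)(c1ccccc1)c1ccccc1.[Cl-]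
Why: Wittig olefination of a non-enolisable aryl aldehyde with the methoxymethylidene ylide; the amide base is consumed before the aldehyde is added, so the aryl silyl ether is not attacked. The alkene geometry is irrelevant because both isomers hydrolyse to the same aldehyde.

Step 3
Reactants: 3 [4-bromo-2-methoxy-6-(2-methoxyethenyl)phenoxy]triisopropylsilane
Product: 4 [5-bromo-3-methoxy-2-(triisopropylsilyloxy)phenyl]acetaldehyde
Conditions: 2 M aq. HCl, THF, 40 °C
Reagents that add atoms: water, O
Why: Acid hydrolysis of a methyl enol ether (protonation at the benzylic carbon, collapse of the hemiacetal); a hindered aryl TIPS ether is stable to dilute acid. The arylacetaldehyde should be oxidised without storage.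

Step 4
Reactants: 4 [5-bromo-3-methoxy-2-(triisopropylsilyloxy)phenyl]acetaldehyde
Product: 5 [5-bromo-3-methoxy-2-(triisopropylsilyloxy)phenyl]acetic acid
Conditions: NaClO2, NaH2PO4, 2-methyl-2-butene, t-BuOH/H2O, 0 °C → rt
Reagents that add atoms: sodium chlorite, [Na+].[O-]Cl=O
Why: Pinnick oxidation of an aldehyde to the acid under buffered conditions; the alkene scavenges HOCl and so protects the electron-rich ring from chlorination.

Step 5
Reactants: 5 [5-bromo-3-methoxy-2-(triisopropylsilyloxy)phenyl]acetic acid; 6 (4S)-4-benzyl-1,3-oxazolidin-2-one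
Product: 8 (4S)-4-benzyl-3-{[5-bromo-3-methoxy-2-(triisopropylsilyloxy)phenyl]acetyl}-1,3-oxazolidin-2-one, via mixed pivalic anhydride 7 (not isolated)
Conditions: PivCl, Et3N, THF, −20 °C; then LiCl, 6, −20 °C → rt
Reagents that add atoms: none
Why: N-acylation of an oxazolidinone through a mixed pivalic anhydride with LiCl and Et3N; the auxiliary attacks the less hindered arylacetyl carbonyl of 7. No strong base is present, so the silyl ether and the acidic benzylic protons are left alone.

Step 6
Reactants: 9 vanillin (4-hydroxy-3-methoxybenzaldehyde)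
Product: 10 4-(tert-butyldimethylsilyloxy)-3-methoxybenzaldehyde
Conditions: TBSCl, imidazole, DMF, rt
Reagents that add atoms: tert-butyldimethylsilyl chloride, CC(C)(C)[Si](C)(C)Cl
Why: Silyl ether formation on a phenol, so that the aldehyde can meet the boron enolate without a free hydroxyl group.

Step 7
Reactants: 8 (4S)-4-benzyl-3-{[5-bromo-3-methoxy-2-(triisopropylsilyloxy)phenyl]acetyl}-1,3-oxazolidin-2-one; 10 4-(tert-butyldimethylsilyloxy)-3-methoxybenzaldehyde
Product: 12 (4S)-4-benzyl-3-[(2S,3S)-2-[5-bromo-3-methoxy-2-(triisopropylsilyloxy)phenyl]-3-[4-(tert-butyldimethylsilyloxy)-3-methoxyphenyl]-3-hydroxypropanoyl]-1,3-oxazolidin-2-one, via Z-boron enolate 11 (not isolated)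
Conditions: Bu2BOTf, i-Pr2NEt, CH2Cl2, −78 → 0 °C; then 10, −78 → 0 °C; pH 7 buffer, MeOH, 30% H2O2, 0 °C
Reagents that add atoms: none
Why: Evans syn aldol reaction: the Z dibutylboron enolate 11 reacts through a closed Zimmerman–Traxler chair with the auxiliary carbonyl turned away from the enolate oxygen, so the benzyl group blocks one face. This sets the aryl-bearing carbon as 2S (the future C3 R of the target) and the carbinol syn to it (3S); the carbinol centre is erased in step 14.

Step 8
Reactants: 12 (4S)-4-benzyl-3-[(2S,3S)-2-[5-bromo-3-methoxy-2-(triisopropylsilyloxy)phenyl]-3-[4-(tert-butyldimethylsilyloxy)-3-methoxyphenyl]-3-hydroxypropanoyl]-1,3-oxazolidin-2-one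
Product: 13 (1S,2R)-2-[5-bromo-3-methoxy-2-(triisopropylsilyloxy)phenyl]-1-[4-(tert-butyldimethylsilyloxy)-3-methoxyphenyl]propane-1,3-diol
Conditions: LiBH4, MeOH (1 equiv), THF, 0 °C
Reagents that add atoms: none
Why: Reductive cleavage of an N-acyl oxazolidinone to the primary alcohol with release of auxiliary 6; the reaction is fast at 0 °C and not basic enough for retro-aldol cleavage or epimerisation of the benzylic centre. The descriptor changes from 2S to 2R only because the acyl carbon becomes CH2OH; aryl bromide and silyl ethers are inert.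

Step 9
Reactants: 14 dihydroconiferyl alcohol [4-(3-hydroxypropyl)-2-methoxyphenol]
Product: 15 4-(3-hydroxypropyl)-2-iodo-6-methoxyphenol
Conditions: I2, KI, NaHCO3, H2O/THF, 0 °C → rt
Reagents that add atoms: iodine, II
Why: Electrophilic aromatic iodination of a phenolate; the para position is blocked by the side chain and one ortho position by the methoxy group, so only the free ortho carbon is activated.

Step 10
Reactants: 15 4-(3-hydroxypropyl)-2-iodo-6-methoxyphenol
Product: 16 tert-butyl{3-[4-(tert-butyldimethylsilyloxy)-3-iodo-5-methoxyphenyl]propoxy}dimethylsilane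
Conditions: TBSCl (2.5 equiv), imidazole, DMF, rt → 40 °C
Reagents that add atoms: tert-butyldimethylsilyl chloride, CC(C)(C)[Si](C)(C)Cl
Why: Silyl ether formation on both the phenol and the primary alcohol; the aryl silyl ether keeps the phenol from cyclising onto the alkyne during steps 11 and 12.

Step 11
Reactants: 16 tert-butyl{3-[4-(tert-butyldimethylsilyloxy)-3-iodo-5-methoxyphenyl]propoxy}dimethylsilane
Product: 17 tert-butyl{3-[4-(tert-butyldimethylsilyloxy)-3-ethynyl-5-methoxyphenyl]propoxy}dimethylsilane
Conditions: HC≡CMgBr, ZnBr2, THF, 0 °C; then 16, Pd(PPh3)4 (5 mol%), THF, rt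
Reagents that add atoms: ethynylmagnesium bromide, C#C[Mg]Br
Why: Negishi cross-coupling of ethynylzinc bromide with an aryl iodide gives the terminal arylacetylene in one step. The zinc acetylide does not attack silyl ethers, and an excess of it suppresses a second arylation.

Step 12
Reactants: 13 (1S,2R)-2-[5-bromo-3-methoxy-2-(triisopropylsilyloxy)phenyl]-1-[4-(tert-butyldimethylsilyloxy)-3-methoxyphenyl]propane-1,3-diol; 17 tert-butyl{3-[4-(tert-butyldimethylsilyloxy)-3-ethynyl-5-methoxyphenyl]propoxy}dimethylsilane
Product: 18 (1S,2R)-2-[5-({2-(tert-butyldimethylsilyloxy)-5-[3-(tert-butyldimethylsilyloxy)propyl]-3-methoxyphenyl}ethynyl)-3-methoxy-2-(triisopropylsilyloxy)phenyl]-1-[4-(tert-butyldimethylsilyloxy)-3-methoxyphenyl]propane-1,3-diol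
Conditions: Pd(PhCN)2Cl2 (3 mol%), [(t-Bu)3PH]BF4 (6 mol%), CuI (2 mol%), i-Pr2NH, 1,4-dioxane, rt, degassed
Reagents that add atoms: none
Why: Sonogashira coupling; the bulky, electron-rich tri-tert-butylphosphine allows oxidative addition to the electron-rich but unhindered aryl bromide at room temperature. At that temperature the silyl ethers and the free diol survive, and the silylated ortho phenol cannot close onto the new alkyne.

Step 13
Reactants: 18 (1S,2R)-2-[5-({2-(tert-butyldimethylsilyloxy)-5-[3-(tert-butyldimethylsilyloxy)propyl]-3-methoxyphenyl}ethynyl)-3-methoxy-2-(triisopropylsilyloxy)phenyl]-1-[4-(tert-butyldimethylsilyloxy)-3-methoxyphenyl]propane-1,3-diol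
Product: 19 (1S,2R)-1-(4-hydroxy-3-methoxyphenyl)-2-(2-hydroxy-5-{[2-hydroxy-5-(3-hydroxypropyl)-3-methoxyphenyl]ethynyl}-3-methoxyphenyl)propane-1,3-diol
Conditions: Bu4NF (6 equiv), AcOH (6 equiv), THF, 0 °C → rt, under argon
Reagents that add atoms: none
Why: Fluoride-induced cleavage of all four silyl ethers, driven by Si–F bond formation. Acetic acid keeps the phenols protonated, so the 2-alkynylphenoxide does not cyclise and the polyphenol is not oxidised, and the near-neutral medium does not ionise the benzylic alcohol.

Step 14
Reactants: 19 (1S,2R)-1-(4-hydroxy-3-methoxyphenyl)-2-(2-hydroxy-5-{[2-hydroxy-5-(3-hydroxypropyl)-3-methoxyphenyl]ethynyl}-3-methoxyphenyl)propane-1,3-diol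
Product: 22 4-[(2S,3R)-3-(hydroxymethyl)-5-[5-(3-hydroxypropyl)-7-methoxy-1-benzofuran-2-yl]-7-methoxy-2,3-dihydro-1-benzofuran-2-yl]-2-methoxyphenol (CNP0308311.1), via benzofuran diol 20 (not isolated), via quinone methide 21 (not isolated)
Conditions: AuCl3 (5 mol%), MeCN (0.01 M), rt; then TsOH·H2O (10 mol%), rt → 40 °C, same flask
Reagents that add atoms: none
Why: AuCl3 binds the diarylalkyne and the phenol ortho to it adds anti to the metal at the distal alkyne carbon (5-endo-dig, closing the furan ring at O1'–C2'); protodeauration of the 3-aurated benzofuran releases benzofuran diol 20 and the catalyst. The closest known reaction type is the gold-catalysed cycloisomerisation of 2-alkynylphenols to 2-arylbenzofurans. Acid (HCl set free from AuCl3 by the hydroxyl groups, reinforced by TsOH added to the same flask) then ionises the 4-hydroxybenzylic alcohol to p-quinone methide 21, and the central-ring phenol adds to its exocyclic carbon (5-exo-trig, closing the dihydrofuran ring at O1–C2) with rearomatisation. The closest known reaction type for this half is the acid-mediated dehydrative cyclisation of 1-aryl-2-(2-hydroxyaryl)propane-1,3-diols to trans-2-aryl-2,3-dihydrobenzofurans. The new C2 centre is controlled by C3: the planar methide erases the carbinol configuration, the phenol adds anti to the hydroxymethyl group, and because the benzylic aryl ether re-ionises under the conditions any cis ring reopens and settles as the trans (2S,3R) isomer. Chemoselectivity rests on geometry: only the ortho phenol can reach the alkyne (the central-ring phenol is para to it and the guaiacyl phenol is remote), only the central-ring phenol can reach the methide carbon through a five-membered ring, and the primary alcohols could only form an oxetane or add intermolecularly and reversibly. High dilution disfavours intermolecular capture of 21 by the electron-rich arenes.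

## Compound list

1 | 5-bromo-2-hydroxy-3-methoxybenzaldehyde | COc1cc(Br)cc(C=O)c1O | starting material
2 | 5-bromo-3-methoxy-2-(triisopropylsilyloxy)benzaldehyde | COc1cc(Br)cc(C=O)c1O[Si](C(C)C)(C(C)C)C(C)C | intermediate
3 | [4-bromo-2-methoxy-6-(2-methoxyethenyl)phenoxy]triisopropylsilane (E/Z mixture) | COC=Cc1cc(Br)cc(OC)c1O[Si](C(C)C)(C(C)C)C(C)C | intermediate
4 | [5-bromo-3-methoxy-2-(triisopropylsilyloxy)phenyl]acetaldehyde | O=CCc1cc(Br)cc(OC)c1O[Si](C(C)C)(C(C)C)C(C)C | intermediate
5 | [5-bromo-3-methoxy-2-(triisopropylsilyloxy)phenyl]acetic acid | OC(=O)Cc1cc(Br)cc(OC)c1O[Si](C(C)C)(C(C)C)C(C)C | intermediate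
6 | (4S)-4-benzyl-1,3-oxazolidin-2-one | O=C1OC[C@H](Cc2ccccc2)N1 | starting material
7 | [5-bromo-3-methoxy-2-(triisopropylsilyloxy)phenyl]acetic 2,2-dimethylpropanoic anhydride (formed in the flask) | CC(C)(C)C(=O)OC(=O)Cc1cc(Br)cc(OC)c1O[Si](C(C)C)(C(C)C)C(C)C | intermediate
8 | (4S)-4-benzyl-3-{[5-bromo-3-methoxy-2-(triisopropylsilyloxy)phenyl]acetyl}-1,3-oxazolidin-2-one | O=C1OC[C@H](Cc2ccccc2)N1C(=O)Cc1cc(Br)cc(OC)c1O[Si](C(C)C)(C(C)C)C(C)C | intermediate
9 | vanillin (4-hydroxy-3-methoxybenzaldehyde) | COc1cc(C=O)ccc1O | starting material
10 | 4-(tert-butyldimethylsilyloxy)-3-methoxybenzaldehyde | COc1cc(C=O)ccc1O[Si](C)(C)C(C)(C)C | intermediate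
11 | Z dibutylboron enolate of 8 (formed in the flask) | CCCCB(CCCC)O/C(=C\c1cc(Br)cc(OC)c1O[Si](C(C)C)(C(C)C)C(C)C)N1C(=O)OC[C@@H]1Cc1ccccc1 | intermediate
12 | (4S)-4-benzyl-3-[(2S,3S)-2-[5-bromo-3-methoxy-2-(triisopropylsilyloxy)phenyl]-3-[4-(tert-butyldimethylsilyloxy)-3-methoxyphenyl]-3-hydroxypropanoyl]-1,3-oxazolidin-2-one | O=C1OC[C@H](Cc2ccccc2)N1C(=O)[C@@H](c1cc(Br)cc(OC)c1O[Si](C(C)C)(C(C)C)C(C)C)[C@H](O)c1ccc(O[Si](C)(C)C(C)(C)C)c(OC)c1 | intermediate
13 | (1S,2R)-2-[5-bromo-3-methoxy-2-(triisopropylsilyloxy)phenyl]-1-[4-(tert-butyldimethylsilyloxy)-3-methoxyphenyl]propane-1,3-diol | OC[C@@H](c1cc(Br)cc(OC)c1O[Si](C(C)C)(C(C)C)C(C)C)[C@H](O)c1ccc(O[Si](C)(C)C(C)(C)C)c(OC)c1 | intermediate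
14 | dihydroconiferyl alcohol [4-(3-hydroxypropyl)-2-methoxyphenol] | COc1cc(CCCO)ccc1O | starting material
15 | 4-(3-hydroxypropyl)-2-iodo-6-methoxyphenol | COc1cc(CCCO)cc(I)c1O | intermediate
16 | tert-butyl{3-[4-(tert-butyldimethylsilyloxy)-3-iodo-5-methoxyphenyl]propoxy}dimethylsilane | COc1cc(CCCO[Si](C)(C)C(C)(C)C)cc(I)c1O[Si](C)(C)C(C)(C)C | intermediate
17 | tert-butyl{3-[4-(tert-butyldimethylsilyloxy)-3-ethynyl-5-methoxyphenyl]propoxy}dimethylsilane | COc1cc(CCCO[Si](C)(C)C(C)(C)C)cc(C#C)c1O[Si](C)(C)C(C)(C)C | intermediate
18 | (1S,2R)-2-[5-({2-(tert-butyldimethylsilyloxy)-5-[3-(tert-butyldimethylsilyloxy)propyl]-3-methoxyphenyl}ethynyl)-3-methoxy-2-(triisopropylsilyloxy)phenyl]-1-[4-(tert-butyldimethylsilyloxy)-3-methoxyphenyl]propane-1,3-diol | OC[C@@H](c1cc(C#Cc2cc(CCCO[Si](C)(C)C(C)(C)C)cc(OC)c2O[Si](C)(C)C(C)(C)C)cc(OC)c1O[Si](C(C)C)(C(C)C)C(C)C)[C@H](O)c1ccc(O[Si](C)(C)C(C)(C)C)c(OC)c1 | intermediate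
19 | (1S,2R)-1-(4-hydroxy-3-methoxyphenyl)-2-(2-hydroxy-5-{[2-hydroxy-5-(3-hydroxypropyl)-3-methoxyphenyl]ethynyl}-3-methoxyphenyl)propane-1,3-diol | OC[C@@H](c1cc(C#Cc2cc(CCCO)cc(OC)c2O)cc(OC)c1O)[C@H](O)c1ccc(O)c(OC)c1 | intermediate
20 | (1S,2R)-1-(4-hydroxy-3-methoxyphenyl)-2-{2-hydroxy-5-[5-(3-hydroxypropyl)-7-methoxy-1-benzofuran-2-yl]-3-methoxyphenyl}propane-1,3-diol (formed in the flask) | OC[C@@H](c1cc(-c2cc3cc(CCCO)cc(OC)c3o2)cc(OC)c1O)[C@H](O)c1ccc(O)c(OC)c1 | intermediate
21 | 4-[(2R)-3-hydroxy-2-{2-hydroxy-5-[5-(3-hydroxypropyl)-7-methoxy-1-benzofuran-2-yl]-3-methoxyphenyl}propylidene]-2-methoxycyclohexa-2,5-dien-1-one (formed in the flask) | OC[C@@H](c1cc(-c2cc3cc(CCCO)cc(OC)c3o2)cc(OC)c1O)C=C1C=CC(=O)C(OC)=C1 | intermediate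
22 | 4-[(2S,3R)-3-(hydroxymethyl)-5-[5-(3-hydroxypropyl)-7-methoxy-1-benzofuran-2-yl]-7-methoxy-2,3-dihydro-1-benzofuran-2-yl]-2-methoxyphenol (CNP0308311.1) | COc1cc([C@H]2Oc3c(OC)cc(-c4cc5cc(CCCO)cc(OC)c5o4)cc3[C@@H]2CO)ccc1O | target

## Step count and risk

Total step count: 14. Longest linear sequence: 10 steps (steps 1, 2, 3, 4, 5, 7, 8, 12, 13 and 14, from 1).

**Step 14 (key step).** Three things are most likely to go wrong. The electron-rich phenols may reduce trivalent gold to the metal before the alkyne is consumed. The quinone methide may be captured intermolecularly by the electron-rich rings, leading to oligomers. The methide may lose its adjacent proton to give a stilbene, which would erode C3. The one-flask merger of the two closures is the untested part. Fallback: the two rings are closed in separate, known operations starting from 19. Amberlyst-15 in MeCN at rt closes only the dihydrofuran ring through the quinone methide and should give 2-{[(2S,3R)-2-(4-hydroxy-3-methoxyphenyl)-3-(hydroxymethyl)-7-methoxy-2,3-dihydro-1-benzofuran-5-yl]ethynyl}-4-(3-hydroxypropyl)-6-methoxyphenol F5. K2CO3 in DMF at 60 °C then adds the phenoxide across the alkyne (base-mediated 5-endo-dig closure), and the route is rejoined at 22.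

**Step 12.** Oxidative addition to the electron-rich aryl bromide may be slow, which gives the copper acetylide time for oxidative homocoupling. Warming to compensate invites amine-induced loss of the aryl silyl ether next to the alkyne and premature cyclisation. Fallback: the halogen is changed, starting from 13. An aromatic Finkelstein exchange (CuI, NaI, trans-N,N'-dimethylcyclohexane-1,2-diamine, 1,4-dioxane, 110 °C) should give (1S,2R)-1-[4-(tert-butyldimethylsilyloxy)-3-methoxyphenyl]-2-[5-iodo-3-methoxy-2-(triisopropylsilyloxy)phenyl]propane-1,3-diol F4. F4 couples with 17 under ordinary Sonogashira conditions (PdCl2(PPh3)2, CuI, Et3N, THF, rt), and the route is rejoined at 18.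

**Step 7.** The aldol addition may be incomplete or reversible and facial selectivity may be eroded, because the arylacetyl enolate is stabilised and crowded by the ortho silyloxy group and the aldehyde is deactivated by its para oxygen. The doubly activated C2–H of 12 may also epimerise during work-up. Fallback: a titanium enolate of a reductively more labile auxiliary is used, starting from 5. Coupling with (4S)-4-benzyl-1,3-thiazolidine-2-thione (DCC, DMAP, CH2Cl2) gives (4S)-4-benzyl-3-{[5-bromo-3-methoxy-2-(triisopropylsilyloxy)phenyl]acetyl}-1,3-thiazolidine-2-thione F1. Its syn aldol reaction with 10 (TiCl4, i-Pr2NEt, N-methylpyrrolidinone, CH2Cl2, −78 °C) gives (4S)-4-benzyl-3-[(2S,3S)-2-[5-bromo-3-methoxy-2-(triisopropylsilyloxy)phenyl]-3-[4-(tert-butyldimethylsilyloxy)-3-methoxyphenyl]-3-hydroxypropanoyl]-1,3-thiazolidine-2-thione F2. NaBH4 in THF/EtOH at 0 °C removes the auxiliary, and the route is rejoined at 13.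

**Step 13.** Cleavage of the hindered aryl TIPS ether may be incomplete under buffered fluoride. With less buffer the 2-alkynylphenoxide may close to the benzofuran, giving mixtures of 19 and 20, and the polyphenol may oxidise in air. Fallback: the fluoride-induced closure is made deliberate, starting from 18. Unbuffered Bu4NF in THF at 60 °C removes the silyl groups and closes the benzofuran in the same operation, giving 20 as an isolated compound (no new compound is made, entry F0). The route is rejoined at 20, which the acid stage of step 14 (TsOH·H2O, MeCN) converts into 22.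

**Step 11.** The ethynyl nucleophile may be arylated twice, since any doubly metallated acetylene gives the diarylacetylene. Oxidative addition next to the bulky silyloxy group may also be slow. Fallback: the alkyne is introduced in protected form, starting from 16. Sonogashira coupling with trimethylsilylacetylene (PdCl2(PPh3)2, CuI, Et3N, THF, 40 °C) gives tert-butyl{3-[4-(tert-butyldimethylsilyloxy)-3-methoxy-5-(trimethylsilylethynyl)phenyl]propoxy}dimethylsilane F3. Its C–Si bond is cleaved selectively with AgNO3 (10 mol%) in acetone/H2O, which leaves the silyl ethers intact, and the route is rejoined at 17.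

## Further compounds

F1 | step 7 | (4S)-4-benzyl-3-{[5-bromo-3-methoxy-2-(triisopropylsilyloxy)phenyl]acetyl}-1,3-thiazolidine-2-thione | S=C1SC[C@H](Cc2ccccc2)N1C(=O)Cc1cc(Br)cc(OC)c1O[Si](C(C)C)(C(C)C)C(C)C
F2 | step 7 | (4S)-4-benzyl-3-[(2S,3S)-2-[5-bromo-3-methoxy-2-(triisopropylsilyloxy)phenyl]-3-[4-(tert-butyldimethylsilyloxy)-3-methoxyphenyl]-3-hydroxypropanoyl]-1,3-thiazolidine-2-thione | S=C1SC[C@H](Cc2ccccc2)N1C(=O)[C@@H](c1cc(Br)cc(OC)c1O[Si](C(C)C)(C(C)C)C(C)C)[C@H](O)c1ccc(O[Si](C)(C)C(C)(C)C)c(OC)c1
F3 | step 11 | tert-butyl{3-[4-(tert-butyldimethylsilyloxy)-3-methoxy-5-(trimethylsilylethynyl)phenyl]propoxy}dimethylsilane | COc1cc(CCCO[Si](C)(C)C(C)(C)C)cc(C#C[Si](C)(C)C)c1O[Si](C)(C)C(C)(C)C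
F4 | step 12 | (1S,2R)-1-[4-(tert-butyldimethylsilyloxy)-3-methoxyphenyl]-2-[5-iodo-3-methoxy-2-(triisopropylsilyloxy)phenyl]propane-1,3-diol | OC[C@@H](c1cc(I)cc(OC)c1O[Si](C(C)C)(C(C)C)C(C)C)[C@H](O)c1ccc(O[Si](C)(C)C(C)(C)C)c(OC)c1
F0 | step 13 | none | none
F5 | step 14 | 2-{[(2S,3R)-2-(4-hydroxy-3-methoxyphenyl)-3-(hydroxymethyl)-7-methoxy-2,3-dihydro-1-benzofuran-5-yl]ethynyl}-4-(3-hydroxypropyl)-6-methoxyphenol | COc1cc([C@H]2Oc3c(OC)cc(C#Cc4cc(CCCO)cc(OC)c4O)cc3[C@@H]2CO)ccc1O
A1 | alternative 1 | (2S)-2-(4-benzyloxy-3-methoxyphenyl)-6-bromo-8-methoxy-2,3-dihydro-4H-chromen-4-one | COc1cc([C@@H]2CC(=O)c3cc(Br)cc(OC)c3O2)ccc1OCc1ccccc1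
A2 | alternative 1 | methyl (2S,3S)-2-(4-benzyloxy-3-methoxyphenyl)-5-bromo-7-methoxy-2,3-dihydro-1-benzofuran-3-carboxylate | COc1cc([C@H]2Oc3c(OC)cc(Br)cc3[C@@H]2C(=O)OC)ccc1OCc1ccccc1
A3 | alternative 2 | 5-[(2S,3R)-2-(4-benzyloxy-3-methoxyphenyl)-3-(benzyloxymethyl)-7-methoxy-2,3-dihydro-1-benzofuran-5-yl]furan-3-carbaldehyde | COc1cc([C@H]2Oc3c(OC)cc(-c4cc(C=O)co4)cc3[C@@H]2COCc2ccccc2)ccc1OCc1ccccc1
A4 | alternative 2 | (3E)-4-{5-[(2S,3R)-2-(4-benzyloxy-3-methoxyphenyl)-3-(benzyloxymethyl)-7-methoxy-2,3-dihydro-1-benzofuran-5-yl]furan-3-yl}-3-(methoxycarbonyl)but-3-enoic acid | COc1cc([C@H]2Oc3c(OC)cc(-c4cc(/C=C(\CC(=O)O)C(=O)OC)co4)cc3[C@@H]2COCc2ccccc2)ccc1OCc1ccccc1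
A5 | alternative 2 | methyl 7-acetoxy-2-[(2S,3R)-2-(4-benzyloxy-3-methoxyphenyl)-3-(benzyloxymethyl)-7-methoxy-2,3-dihydro-1-benzofuran-5-yl]-1-benzofuran-5-carboxylate | COc1cc([C@H]2Oc3c(OC)cc(-c4cc5cc(C(=O)OC)cc(OC(C)=O)c5o4)cc3[C@@H]2COCc2ccccc2)ccc1OCc1ccccc1
A6 | alternative 3 | 4-benzyl-3-[(2E)-3-(4-hydroxy-3-methoxyphenyl)prop-2-enoyl]-1,3-oxazolidin-2-one (one enantiomer; the SMILES of A6 and A8 omit the configuration of the auxiliary) | COc1cc(/C=C/C(=O)N2C(Cc3ccccc3)COC2=O)ccc1O
A7 | alternative 3 | 4-[5-(3-hydroxypropyl)-7-methoxy-1-benzofuran-2-yl]-2-methoxyphenol | COc1cc(-c2cc3cc(CCCO)cc(OC)c3o2)ccc1O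
A8 | alternative 3 | 4-benzyl-3-{[(2S,3S)-2-(4-hydroxy-3-methoxyphenyl)-5-[5-(3-hydroxypropyl)-7-methoxy-1-benzofuran-2-yl]-7-methoxy-2,3-dihydro-1-benzofuran-3-yl]carbonyl}-1,3-oxazolidin-2-one | COc1cc([C@H]2Oc3c(OC)cc(-c4cc5cc(CCCO)cc(OC)c5o4)cc3[C@@H]2C(=O)N2C(Cc3ccccc3)COC2=O)ccc1O
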